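**Synthetic plan**

- Cuts: the quinone ring bonds C1–C6 and C4–C5 and the bond from C2 to C3 of indole A (quinone numbering: C1=O, C2 indolyl A, C3 OH, C4=O, C5 indol-3-yl B, C6 prenyl); both N–H groups are masked as N-SEM and the C3 hydroxyl as OMe.
- Enabling feature: C1(=O)–C2(aryl)=C3(O)–C4(=O) is the four-carbon ring of squaric acid with three of its oxygens, and C5=C6 is a 1-(indol-3-yl)alkene with the prenyl group on its far carbon, so one 4-alkenyl-4-hydroxycyclobutenone holds all six ring carbons.
- Forward order: indole A is closed by Fischer synthesis and bonded through C3 to the cyclobutenedione; the Shapiro-derived alkenyllithium of fragment B adds to the dione; heating expands the four-membered ring to the benzenoid ring.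
- Finish: oxidation to the quinone, hydrolysis of the vinylogous methyl ester, removal of both SEM groups.
- Stereochemistry: the target has no stereocentre and no stereogenic alkene; the racemic carbinol carbon and the alkene geometry of the cyclobutenone are erased in the ring expansion.

Key step: step 10

Remark: SEM stands for [2-(trimethylsilyl)ethoxy]methyl; the carbinol carbon of the cyclobutenone and the sp3 carbon of the transient cyclohexadienone are the only stereocentres on the way, both form racemic and neither survives, so no enantiocontrol is planned.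

**Route**

Step 1
Reactants: 1 prenyl bromide
Product: 4 3,3-dimethylpent-4-en-2-one, via prenylzinc bromide 2 (not isolated), via bromozinc ketiminate 3 (not isolated)
Conditions: Zn dust, THF, 0 °C to rt; MeCN, rt; then 1 M HCl, rt
Reagents that add atoms: acetonitrile CC#N; water O
Why: The allylic zinc bromide adds to the nitrile with allylic transposition through a cyclic six-membered transition state, so the new C–C bond forms at the dimethyl-bearing carbon, and the zinc ketiminate resists a second addition and is hydrolysed by acid to the ketone (Barbier-type allylzinc addition to a nitrile).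

Step 2
Reactants: 4 3,3-dimethylpent-4-en-2-one; 5 phenylhydrazine
Product: 7 2-(2-methylbut-3-en-2-yl)-1H-indole, via phenylhydrazone 6 (not isolated)
Conditions: PhNHNH2, AcOH (cat.), EtOH, 70 °C; evaporate; ZnCl2, AcOH, 90 °C
Reagents that add atoms: none
Why: Fischer indole synthesis, in which the hydrazone can tautomerise to the ene-hydrazine only toward the methyl group because the other alpha carbon is quaternary, so the [3,3]-sigmatropic shift and loss of ammonia put the tert-alkyl group on indole C2 and leave C3 free.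

Step 3
Reactants: 7 2-(2-methylbut-3-en-2-yl)-1H-indole
Product: 8 2-(2-methylbut-3-en-2-yl)-1-SEM-indole
Conditions: NaH, DMF, 0 °C; SEMCl, 0 °C to rt
Reagents that add atoms: 2-(trimethylsilyl)ethoxymethyl chloride C[Si](C)(C)CCOCCl
Why: N-alkylation of the sodium indolide by the reactive alpha-chloro ether (SN2) should proceed even beside the tert-alkyl group and removes the acidic N–H before the organolithium step.

Step 4
Reactants: 9 squaric acid
Product: 10 squaric acid dichloride
Conditions: (COCl)2, DMF (cat.), 1,2-dichloroethane, 60 °C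
Reagents that add atoms: oxalyl chloride O=C(Cl)C(=O)Cl
Why: The chloroiminium salt formed from oxalyl chloride and DMF converts both vinylogous acid hydroxyls into vinylogous acid chlorides (Vilsmeier-type acid chloride formation).

Step 5
Reactants: 8 2-(2-methylbut-3-en-2-yl)-1-SEM-indole; 10 squaric acid dichloride
Product: 12 3-methoxy-4-[2-(2-methylbut-3-en-2-yl)-1-SEM-indol-3-yl]cyclobut-3-ene-1,2-dione, via semisquaric chloride 11 (not isolated)
Conditions: 10 (1.2 equiv), 2,6-di-tert-butylpyridine (2.2 equiv), CH2Cl2, 0 °C to rt; then MeOH, rt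
Reagents that add atoms: methanol CO
Why: Uncatalysed Friedel–Crafts-type addition–elimination of the electron-rich indole C3 (C2 and N are blocked) on the vinylogous acid chloride, with the bulky neighbour and the deactivated mono-adduct preventing a second arylation, is followed by methanolysis of the remaining chloride by the same addition–elimination path, while the hindered pyridine takes up HCl so that the SEM group and the alkene are spared.

Step 6
Reactants: 13 3-acetylindole
Product: 14 3-acetyl-1-SEM-indole
Conditions: NaH, DMF, 0 °C; SEMCl, 0 °C to rt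
Reagents that add atoms: 2-(trimethylsilyl)ethoxymethyl chloride C[Si](C)(C)CCOCCl
Why: The vinylogous amide N–H is acidic and its sodium salt is alkylated on nitrogen by SEMCl (SN2 N-alkylation), giving a group that tolerates amide bases and organolithiums.

Step 7
Reactants: 14 3-acetyl-1-SEM-indole; 1 prenyl bromide
Product: 15 5-methyl-1-(1-SEM-indol-3-yl)hex-4-en-1-one
Conditions: LiN(iPr)2, THF, -78 °C; prenyl bromide, -78 to -20 °C
Reagents that add atoms: none
Why: Kinetic lithium enolate alkylation, in which the amide base removes a proton from the acetyl CH3 (the only enolisable position and far more acidic than indole C2–H) and the enolate is C-alkylated by the allylic bromide at its primary carbon (SN2), low temperature and a slight excess of enolate limiting dialkylation.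

Step 8
Reactants: 15 5-methyl-1-(1-SEM-indol-3-yl)hex-4-en-1-one
Product: 16 (E)-2,4,6-triisopropylbenzenesulfonyl hydrazone of 15
Conditions: 2,4,6-iPr3C6H2SO2NHNH2, conc. HCl (cat.), THF–MeOH, rt
Reagents that add atoms: 2,4,6-triisopropylbenzenesulfonyl hydrazide CC(C)c1cc(C(C)C)c(S(=O)(=O)NN)c(C(C)C)c1
Why: Acid-catalysed condensation of the ketone with the sulfonyl hydrazide (hydrazone formation) should give the isomer with the sulfonamide nitrogen on the side of the CH2 group and away from the larger indolyl group, which is the arrangement needed for syn deprotonation.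

Step 9
Reactants: 16 (E)-2,4,6-triisopropylbenzenesulfonyl hydrazone of 15; 12 3-methoxy-4-[2-(2-methylbut-3-en-2-yl)-1-SEM-indol-3-yl]cyclobut-3-ene-1,2-dione
Product: 18 rac-4-hydroxy-3-methoxy-4-[(E)-5-methyl-1-(1-SEM-indol-3-yl)hexa-1,4-dien-1-yl]-2-[2-(2-methylbut-3-en-2-yl)-1-SEM-indol-3-yl]cyclobut-2-en-1-one, via alkenyllithium 17 (not isolated)
Conditions: 16 (1.3 equiv), n-BuLi (2.05 equiv per 16), THF, -78 °C, then 0 °C until N2 evolution ends; recool to -78 °C, add 12 in THF; aq. NH4Cl, -78 °C
Reagents that add atoms: none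
Why: Shapiro reaction, in which the second equivalent of n-BuLi removes a syn alpha-CH2 proton of the lithiated hydrazone and loss of sulfinate and N2 gives alkenyllithium 17, which adds 1,2 to the ketone-like carbonyl beside the methoxy-bearing carbon of 12 (the other carbonyl is a vinylogous ester and is shielded by the twisted 2-tert-alkylindolyl group), as organolithiums do with 3-alkoxy-4-arylcyclobutenediones, the carbinol carbon forming racemic.

Step 10
Reactants: 18 rac-4-hydroxy-3-methoxy-4-[(E)-5-methyl-1-(1-SEM-indol-3-yl)hexa-1,4-dien-1-yl]-2-[2-(2-methylbut-3-en-2-yl)-1-SEM-indol-3-yl]cyclobut-2-en-1-one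
Product: 21 3-methoxy-2-[2-(2-methylbut-3-en-2-yl)-1-SEM-indol-3-yl]-5-(1-SEM-indol-3-yl)-6-(3-methylbut-2-en-1-yl)benzene-1,4-diol, via dienylketene 19 (not isolated), via cyclohexadienone 20 (not isolated)
Conditions: toluene (degassed), 110 °C, Ar, dark
Reagents that add atoms: none
Why: Heating opens the cyclobutenone by conrotatory 4-pi electrocyclic cleavage of the C1–C4 bond, the C4 hydroxyl rotating outward (torquoselectivity of a donor substituent) so that the alkenyl group lies cis to the ketene in dienylketene 19. The ketene carbon then bonds to the alkene carbon carrying the prenyl CH2 in a thermal 6-pi electrocyclisation that closes the only new ring, the six-membered carbocycle, as cyclohexa-2,4-dienone 20, and enolisation of its single sp3 C–H gives the aromatic hydroquinone. This is the known thermal ring expansion of squarate-derived 4-alkenyl-4-hydroxycyclobutenones to hydroquinones (Moore rearrangement). No stereocentre survives, because the carbinol carbon becomes an aryl C–OH carbon, the sp3 carbon of 20 is transient and the alkene geometry is lost on ring closure. The substitution pattern needs no selectivity here, since step 9 has already fixed indolyl A and OMe on C2 and C3 and indolyl B and the prenyl chain on C5 and C6. Closure onto the conjugated alkene should outrun ketene [2+2] addition to the two isolated alkenes and attack on C2 of indole B (a seven-membered ring), because only the 6-pi path leads to an aromatic ring.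

Step 11
Reactants: 21 3-methoxy-2-[2-(2-methylbut-3-en-2-yl)-1-SEM-indol-3-yl]-5-(1-SEM-indol-3-yl)-6-(3-methylbut-2-en-1-yl)benzene-1,4-diol
Product: 22 3-methoxy-2-[2-(2-methylbut-3-en-2-yl)-1-SEM-indol-3-yl]-5-(1-SEM-indol-3-yl)-6-(3-methylbut-2-en-1-yl)-1,4-benzoquinone
Conditions: Ag2O, MgSO4, Et2O, rt
Reagents that add atoms: none
Why: Two-electron oxidation of a para-hydroquinone to the quinone by Ag2O under neutral conditions should leave the indoles, the alkenes and the SEM groups untouched.

Step 12
Reactants: 22 3-methoxy-2-[2-(2-methylbut-3-en-2-yl)-1-SEM-indol-3-yl]-5-(1-SEM-indol-3-yl)-6-(3-methylbut-2-en-1-yl)-1,4-benzoquinone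
Product: 23 3-hydroxy-2-[2-(2-methylbut-3-en-2-yl)-1-SEM-indol-3-yl]-5-(1-SEM-indol-3-yl)-6-(3-methylbut-2-en-1-yl)-1,4-benzoquinone
Conditions: NaOH (2 M aq), MeOH–THF, 50 °C; then 1 M HCl, 0 °C, to pH 3
Reagents that add atoms: sodium hydroxide [Na+].[OH-]
Why: Saponification of the vinylogous methyl ester by addition–elimination of hydroxide at the methoxy-bearing quinone carbon stops at the hydroxyquinone, because the vinylogous carboxylate formed is inert to more hydroxide, and SEM groups are stable to aqueous base.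

Step 13
Reactants: 23 3-hydroxy-2-[2-(2-methylbut-3-en-2-yl)-1-SEM-indol-3-yl]-5-(1-SEM-indol-3-yl)-6-(3-methylbut-2-en-1-yl)-1,4-benzoquinone
Product: 24 target CNP0134649.0
Conditions: Bu4NF (1 M in THF, excess), DMPU, 65 °C, Ar; then cold 0.5 M HCl to pH 3
Reagents that add atoms: none
Why: Fluoride attacks silicon and fragments each SEM group to fluorotrimethylsilane, ethylene and an N-hydroxymethyl anion that expels formaldehyde (standard N-SEM cleavage), while the hydroxyquinone is held as its unreactive tetrabutylammonium enolate until the mild acid work-up.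

**Compound list**

1 | prenyl bromide (1-bromo-3-methylbut-2-ene) | CC(C)=CCBr | starting material
2 | prenylzinc bromide, (3-methylbut-2-en-1-yl)zinc bromide (formed in the flask, not isolated) | CC(C)=CC[Zn]Br | intermediate
3 | bromozinc ketiminate, N-bromozinc imine of 3,3-dimethylpent-4-en-2-one (not isolated) | CC(=N[Zn]Br)C(C)(C)C=C | intermediate
4 | 3,3-dimethylpent-4-en-2-one | CC(=O)C(C)(C)C=C | intermediate
5 | phenylhydrazine | NNc1ccccc1 | starting material
6 | (E)-phenylhydrazone of 4 (not isolated) | C/C(=N\Nc1ccccc1)C(C)(C)C=C | intermediate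
7 | 2-(2-methylbut-3-en-2-yl)-1H-indole | C=CC(C)(C)c1cc2ccccc2[nH]1 | intermediate
8 | 2-(2-methylbut-3-en-2-yl)-1-{[2-(trimethylsilyl)ethoxy]methyl}indole | C=CC(C)(C)c1cc2ccccc2n1COCC[Si](C)(C)C | intermediate
9 | squaric acid (3,4-dihydroxycyclobut-3-ene-1,2-dione) | O=C1C(=O)C(O)=C1O | starting material
10 | squaric acid dichloride (3,4-dichlorocyclobut-3-ene-1,2-dione) | O=C1C(=O)C(Cl)=C1Cl | intermediate
11 | semisquaric chloride, 3-chloro-4-[2-(2-methylbut-3-en-2-yl)-1-SEM-indol-3-yl]cyclobut-3-ene-1,2-dione (not isolated) | O=C1C(=O)C(Cl)=C1c1c(C(C)(C)C=C)n(COCC[Si](C)(C)C)c2ccccc12 | intermediate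
12 | 3-methoxy-4-[2-(2-methylbut-3-en-2-yl)-1-SEM-indol-3-yl]cyclobut-3-ene-1,2-dione | COC1=C(c2c(C(C)(C)C=C)n(COCC[Si](C)(C)C)c3ccccc23)C(=O)C1=O | intermediate
13 | 3-acetylindole, 1-(1H-indol-3-yl)ethanone | CC(=O)c1c[nH]c2ccccc12 | starting material
14 | 3-acetyl-1-SEM-indole | CC(=O)c1cn(COCC[Si](C)(C)C)c2ccccc12 | intermediate
15 | 5-methyl-1-(1-SEM-indol-3-yl)hex-4-en-1-one | CC(C)=CCCC(=O)c1cn(COCC[Si](C)(C)C)c2ccccc12 | intermediate
16 | (E)-2,4,6-triisopropylbenzenesulfonyl hydrazone of 15 (sulfonamide N syn to the CH2 group) | CC(C)=CCC/C(c1cn(COCC[Si](C)(C)C)c2ccccc12)=N\NS(=O)(=O)c1c(C(C)C)cc(C(C)C)cc1C(C)C | intermediate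
17 | alkenyllithium, (Z)-[5-methyl-1-(1-SEM-indol-3-yl)hexa-1,4-dien-1-yl]lithium, Li trans to the CH2 group (not isolated) | [Li]/C(c1cn(COCC[Si](C)(C)C)c2ccccc12)=C/CC=C(C)C | intermediate
18 | rac-4-hydroxy-3-methoxy-4-[(E)-5-methyl-1-(1-SEM-indol-3-yl)hexa-1,4-dien-1-yl]-2-[2-(2-methylbut-3-en-2-yl)-1-SEM-indol-3-yl]cyclobut-2-en-1-one | COC1=C(c2c(C(C)(C)C=C)n(COCC[Si](C)(C)C)c3ccccc23)C(=O)C1(O)/C(c1cn(COCC[Si](C)(C)C)c2ccccc12)=C/CC=C(C)C | intermediate
19 | dienylketene, 4-hydroxy-3-methoxy-9-methyl-2-[2-(2-methylbut-3-en-2-yl)-1-SEM-indol-3-yl]-5-(1-SEM-indol-3-yl)deca-1,3,5,8-tetraen-1-one, alkenyl group cis to the ketene-bearing carbon (not isolated) | O=C=C(c1c(C(C)(C)C=C)n(COCC[Si](C)(C)C)c2ccccc12)/C(OC)=C(/O)\C(c1cn(COCC[Si](C)(C)C)c2ccccc12)=C\CC=C(C)C | intermediate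
20 | cyclohexadienone, rac-4-hydroxy-3-methoxy-2-[2-(2-methylbut-3-en-2-yl)-1-SEM-indol-3-yl]-5-(1-SEM-indol-3-yl)-6-(3-methylbut-2-en-1-yl)cyclohexa-2,4-dien-1-one (not isolated) | O=C1C(CC=C(C)C)C(c2cn(COCC[Si](C)(C)C)c3ccccc23)=C(O)C(OC)=C1c1c(C(C)(C)C=C)n(COCC[Si](C)(C)C)c2ccccc12 | intermediate
21 | 3-methoxy-2-[2-(2-methylbut-3-en-2-yl)-1-SEM-indol-3-yl]-5-(1-SEM-indol-3-yl)-6-(3-methylbut-2-en-1-yl)benzene-1,4-diol | COc1c(O)c(-c2cn(COCC[Si](C)(C)C)c3ccccc23)c(CC=C(C)C)c(O)c1-c1c(C(C)(C)C=C)n(COCC[Si](C)(C)C)c2ccccc12 | intermediate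
22 | 3-methoxy-2-[2-(2-methylbut-3-en-2-yl)-1-SEM-indol-3-yl]-5-(1-SEM-indol-3-yl)-6-(3-methylbut-2-en-1-yl)-1,4-benzoquinone | COC1=C(c2c(C(C)(C)C=C)n(COCC[Si](C)(C)C)c3ccccc23)C(=O)C(CC=C(C)C)=C(c2cn(COCC[Si](C)(C)C)c3ccccc23)C1=O | intermediate
23 | 3-hydroxy-2-[2-(2-methylbut-3-en-2-yl)-1-SEM-indol-3-yl]-5-(1-SEM-indol-3-yl)-6-(3-methylbut-2-en-1-yl)-1,4-benzoquinone | OC1=C(c2c(C(C)(C)C=C)n(COCC[Si](C)(C)C)c3ccccc23)C(=O)C(CC=C(C)C)=C(c2cn(COCC[Si](C)(C)C)c3ccccc23)C1=O | intermediate
24 | target CNP0134649.0, 3-hydroxy-5-(1H-indol-3-yl)-2-[2-(2-methylbut-3-en-2-yl)-1H-indol-3-yl]-6-(3-methylbut-2-en-1-yl)-1,4-benzoquinone | C=CC(C)(C)c1[nH]c2ccccc2c1C1=C(O)C(=O)C(c2c[nH]c3ccccc23)=C(CC=C(C)C)C1=O | target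

**Step count and risks**

Total step count: 13. Longest linear sequence: 9 steps (steps 1, 2, 3, 5, 9, 10, 11, 12, 13, from prenyl bromide to the target).

Steps most likely to fail:

1. Step 9. The alkenyllithium has to survive a period at 0 °C, where proton transfer to it from the doubly allylic CH2 group or from indole C2–H, or protonation by THF, could consume it before the dione is added; incomplete decomposition of the hydrazone dianion would have the same effect. The fallback generates the nucleophile at -78 °C throughout by tin–lithium exchange. It sets out from ketone 15: KN(SiMe3)2 and PhNTf2 (THF, -78 °C) should give the (Z)-enol triflate F1. Coupling with Me3SnSnMe3 under Pd(PPh3)4 catalysis (LiCl, dioxane, 80 °C) should give the (Z)-alkenylstannane F2. MeLi (THF, -78 °C) should then give the (E)-alkenyllithium F3, the geometric isomer of 17, which is added at once to 12 to give the (Z)-cyclobutenone F4. Thermolysis of F4 under the conditions of step 10 erases the alkene geometry, and the route is rejoined at hydroquinone 21.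

2. Step 13. Hot fluoride may degrade the quinone chromophore, or the cleavage may stall at N-hydroxymethyl groups that release formaldehyde only slowly. The fallback removes the SEM groups one oxidation level earlier, where no electrophilic quinone is present. It sets out from hydroquinone 21: Bu4NF in THF–DMPU at 65 °C under strict exclusion of oxygen should give the bis-N–H hydroquinone F5. Ag2O oxidation as in step 11 should give the bis-N–H methoxyquinone F6. NaOH in aqueous MeOH followed by mild acidification, as in step 12, then leads directly to target 24.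

3. Step 5. Substitution of the dichloride at C3 of indole 8 may be slow beside the tert-alkyl group, and the liberated HCl or a second arylation may erode the material. The fallback makes the same bond with reversed polarity. It sets out from 8: NBS (THF, -78 to 0 °C) should give the 3-bromoindole F7. t-BuLi (2 equiv, THF, -78 °C) should give the 3-lithioindole F8, which cannot migrate to C2 because that position is substituted. Addition to commercial dimethyl squarate (3,4-dimethoxycyclobut-3-ene-1,2-dione) at -78 °C should give the carbinol adduct F9. TFAA (CH2Cl2, -78 to 0 °C, then aq. NaHCO3) should ionise the carbinol and release methanol, giving the methyl semisquarate 12, where the route is rejoined.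

**Further compounds**

F1 | step 9 | (Z)-5-methyl-1-(1-SEM-indol-3-yl)hexa-1,4-dien-1-yl trifluoromethanesulfonate | CC(C)=CC/C=C(\OS(=O)(=O)C(F)(F)F)c1cn(COCC[Si](C)(C)C)c2ccccc12
F2 | step 9 | (Z)-trimethyl[5-methyl-1-(1-SEM-indol-3-yl)hexa-1,4-dien-1-yl]stannane | CC(C)=CC/C=C(\[Sn](C)(C)C)c1cn(COCC[Si](C)(C)C)c2ccccc12
F3 | step 9 | (E)-[5-methyl-1-(1-SEM-indol-3-yl)hexa-1,4-dien-1-yl]lithium, Li cis to the CH2 group | CC(C)=CC/C=C(\[Li])c1cn(COCC[Si](C)(C)C)c2ccccc12
F4 | step 9 | rac-4-hydroxy-3-methoxy-4-[(Z)-5-methyl-1-(1-SEM-indol-3-yl)hexa-1,4-dien-1-yl]-2-[2-(2-methylbut-3-en-2-yl)-1-SEM-indol-3-yl]cyclobut-2-en-1-one | COC1=C(c2c(C(C)(C)C=C)n(COCC[Si](C)(C)C)c3ccccc23)C(=O)C1(O)/C(c1cn(COCC[Si](C)(C)C)c2ccccc12)=C\CC=C(C)C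
F5 | step 13 | 5-(1H-indol-3-yl)-3-methoxy-2-[2-(2-methylbut-3-en-2-yl)-1H-indol-3-yl]-6-(3-methylbut-2-en-1-yl)benzene-1,4-diol | COc1c(O)c(-c2c[nH]c3ccccc23)c(CC=C(C)C)c(O)c1-c1c(C(C)(C)C=C)[nH]c2ccccc12
F6 | step 13 | 5-(1H-indol-3-yl)-3-methoxy-2-[2-(2-methylbut-3-en-2-yl)-1H-indol-3-yl]-6-(3-methylbut-2-en-1-yl)-1,4-benzoquinone | COC1=C(c2c(C(C)(C)C=C)[nH]c3ccccc23)C(=O)C(CC=C(C)C)=C(c2c[nH]c3ccccc23)C1=O
F7 | step 5 | 3-bromo-2-(2-methylbut-3-en-2-yl)-1-SEM-indole | C=CC(C)(C)c1c(Br)c2ccccc2n1COCC[Si](C)(C)C
F8 | step 5 | [2-(2-methylbut-3-en-2-yl)-1-SEM-indol-3-yl]lithium | C=CC(C)(C)c1c([Li])c2ccccc2n1COCC[Si](C)(C)C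
F9 | step 5 | rac-4-hydroxy-2,3-dimethoxy-4-[2-(2-methylbut-3-en-2-yl)-1-SEM-indol-3-yl]cyclobut-2-en-1-one | COC1=C(OC)C(O)(c2c(C(C)(C)C=C)n(COCC[Si](C)(C)C)c3ccccc23)C1=O
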